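## Retrosynthetic overview
1. 5 ⇒ 4: the last bond made is the 4-O–CH3 of the trioxygenated ring A, by base-free diazoalkane methylation.
2. 4 ⇒ 3 + AcOH: the C7–OAc bond comes from a catalyst-controlled, rearomatising 1,6-addition to a p-quinone methide. This sets C7 and turns the two C8 enantiomers into separable diastereomers.
3. 3 ⇒ 1 + 2: the C8–O(aryl) bond comes from an oxidative, dearomatising 8-O-4' phenoxyl cross-coupling of two C6–C3 phenols.
4. No ring is built. Both arenes are bought; ring A is dearomatised in step 1 and rearomatised in step 2.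

The target is the threo (7R,8R) = (1R,2R) isomer.

Assumption: 2 is bought as the flavour chemical 4-propenylsyringol (E drawn; an E/Z mixture serves equally, because step 1 erases the alkene geometry).

## Route

Step 1
Reactants: 1 4-allyl-2,6-dimethoxyphenol (3 equiv); 2 (E)-2,6-dimethoxy-4-(prop-1-en-1-yl)phenol (1 equiv)
Product: 3 rac-4-[2-(4-allyl-2,6-dimethoxyphenoxy)propylidene]-2,6-dimethoxycyclohexa-2,5-dien-1-one (p-quinone methide)
Conditions: Ag2O (5 equiv), 4 Å MS, toluene, 20 °C, dark, Ar; premixed 1 + 2 added over 6 h; filter through Celite, concentrate below 20 °C, use the same day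
Reagents that add atoms: none
Why: Biomimetic oxidative phenol cross-coupling (oxidative dearomatisation): Ag2O turns both phenols into phenoxyl radicals, the radical of 2 carries spin at C8 while that of 1 can bond only through oxygen because its ortho and para carbons are substituted, so O–C8 recombination gives a non-phenolic p-quinone methide that cannot be over-oxidised, and inverse addition to excess oxidant holds the radical ratio near the 3:1 feed ratio to suppress homo-coupling of 2; C8 is created racemic here and is sorted in step 2.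

Step 2
Reactants: 3 rac-quinone methide
Product: 4 (1R,2R)-2-(4-allyl-2,6-dimethoxyphenoxy)-1-(4-hydroxy-3,5-dimethoxyphenyl)propyl acetate (threo)
Conditions: TRIP [3,3'-bis(2,4,6-triisopropylphenyl)-BINOL hydrogen phosphate] (10 mol %, used as whichever enantiomer delivers (1R,2R)-4), AcOH (5 equiv), toluene, −40 °C, 24 h; cold pH 7 wash; SiO2 chromatography to separate threo from erythro
Reagents that add atoms: acetic acid, CC(=O)O
Why: Proposed new method: the phosphoric acid H-bonds to the quinone methide carbonyl (flanked by two OMe acceptors) while its P=O holds AcOH in an acid–acid heterodimer, so acetate is delivered to the Re face of C7 in a rearomatising oxa-1,6-addition whatever the configuration at C8; (R)-3 then gives threo (1R,2R)-4 and (S)-3 gives the erythro (1R,2S) isomer, which is removed by chromatography (stereodivergent reaction of a racemate, 50 % maximum yield); the route to 4 runs against the intrinsic erythro bias of such quinone methides (about 3:1), but the enantiomer of 4 would need both the wrong catalyst face and the wrong substrate face, so the ee of 4 exceeds the catalyst's intrinsic selectivity, and uncatalysed AcOH addition is negligible at −40 °C; the closest known reaction types are the chiral phosphoric acid catalysed 1,6-addition of thioacetic acid to p-quinone methides and phosphoric acid/carboxylic acid heterodimer openings of epoxides; the first run shows which TRIP enantiomer leads to Re-face delivery.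

Step 3
Reactants: 4 threo phenolic acetate
Product: 5 (1R,2R)-2-(4-allyl-2,6-dimethoxyphenoxy)-1-(3,4,5-trimethoxyphenyl)propyl acetate (target, CNP0117299.1)
Conditions: CH2N2 (excess, made ex situ from Diazald), Et2O–MeOH 10:1, 0 °C, 12 h
Reagents that add atoms: diazomethane, C=[N+]=[N-]
Why: Diazoalkane O-methylation of a phenol: proton transfer gives a phenoxide/methyldiazonium ion pair that collapses at once, so no free phenoxide lives long enough to expel the benzylic acetate (1,6-elimination back to 3), and C7, C8, the acetate and the allyl group are untouched.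

## Compound list
1 | 4-allyl-2,6-dimethoxyphenol (methoxyeugenol) | C=CCc1cc(OC)c(O)c(OC)c1 | starting material
2 | (E)-2,6-dimethoxy-4-(prop-1-en-1-yl)phenol (4-propenylsyringol) | C/C=C/c1cc(OC)c(O)c(OC)c1 | starting material
3 | rac-4-[2-(4-allyl-2,6-dimethoxyphenoxy)propylidene]-2,6-dimethoxycyclohexa-2,5-dien-1-one (racemic at C8) | C=CCc1cc(OC)c(OC(C)C=C2C=C(OC)C(=O)C(OC)=C2)c(OC)c1 | intermediate
4 | (1R,2R)-2-(4-allyl-2,6-dimethoxyphenoxy)-1-(4-hydroxy-3,5-dimethoxyphenyl)propyl acetate | C=CCc1cc(OC)c(O[C@H](C)[C@H](OC(C)=O)c2cc(OC)c(O)c(OC)c2)c(OC)c1 | intermediate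
5 | (1R,2R)-2-(4-allyl-2,6-dimethoxyphenoxy)-1-(3,4,5-trimethoxyphenyl)propyl acetate | C=CCc1cc(OC)c(O[C@H](C)[C@H](OC(C)=O)c2cc(OC)c(OC)c(OC)c2)c(OC)c1 | target

Total step count: 3. Longest linear sequence: 3.

## Steps most likely to fail, with fallbacks

**Step 2 (highest risk).** The catalyst may not override the erythro bias, or the ee may be low.
- The fallback sets out from 3 and uses the bias instead of fighting it.
- Uncatalysed 1,6-addition of water (acetone/pH 4–5 buffer, 0 °C) gives mainly racemic erythro 2-(4-allyl-2,6-dimethoxyphenoxy)-1-(4-hydroxy-3,5-dimethoxyphenyl)propan-1-ol F1. This compound is base-stable.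
- MeI/K2CO3 in acetone methylates it to racemic erythro 2-(4-allyl-2,6-dimethoxyphenoxy)-1-(3,4,5-trimethoxyphenyl)propan-1-ol F2. The minor threo isomer is removed here by chromatography.
- An acylative kinetic resolution follows, using benzotetramisole, isobutyric anhydride and iPr2NEt, run to about 55 % conversion. The catalyst antipode is chosen so that the 1R alcohol reacts.
- The resolution esterifies one enantiomer to (1R,2S)-2-(4-allyl-2,6-dimethoxyphenoxy)-1-(3,4,5-trimethoxyphenyl)propyl isobutyrate F3. It leaves (1S,2R)-2-(4-allyl-2,6-dimethoxyphenoxy)-1-(3,4,5-trimethoxyphenyl)propan-1-ol F4.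
- A Mitsunobu reaction of F4 with AcOH (PPh3, DIAD, toluene, 0 °C) inverts C7 and installs the acetate in one operation. The fallback comes back to the route at 5.

**Step 1.** Homo-coupling of 2 may dominate, giving a product isomeric with the wanted one. Compound 1 may also be over-oxidised to its vinyl quinone methide.
- The fallback sets out from 1 and builds the same quinone methide by ionic chemistry from the chiral pool.
- Mitsunobu reaction of 1 with ethyl (S)-lactate (PPh3, DIAD, inversion) gives ethyl (R)-2-(4-allyl-2,6-dimethoxyphenoxy)propanoate F5.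
- DIBAL-H at −78 °C gives (R)-2-(4-allyl-2,6-dimethoxyphenoxy)propanal F6, which is used cold and at once.
- Addition of the dianion from 4-bromo-2,6-dimethoxyphenol (n-BuLi, 2.1 equiv, THF, −78 °C) gives (2R)-2-(4-allyl-2,6-dimethoxyphenoxy)-1-(4-hydroxy-3,5-dimethoxyphenyl)propan-1-ol F7. It forms as a C1 epimer mixture, and both epimers converge in the next operations.
- TMSBr in CH2Cl2 gives 4-[(2R)-1-bromo-2-(4-allyl-2,6-dimethoxyphenoxy)propyl]-2,6-dimethoxyphenol F8.
- Shaking F8 with saturated aqueous NaHCO3 eliminates HBr to (R)-4-[2-(4-allyl-2,6-dimethoxyphenoxy)propylidene]-2,6-dimethoxycyclohexa-2,5-dien-1-one F9.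
- This is the route's compound 3 as a single enantiomer, so the fallback comes back at 3. The 50 % ceiling of step 2 is then lifted.

**Step 3.** Methylation may be too slow, or 4 may revert to the quinone methide and scramble C7.
- The fallback sets out from 4 and removes the leaving group before any phenoxide is made.
- DIBAL-H (3.5 equiv, CH2Cl2, −78 °C, acyl–O cleavage, C7–O bond untouched) gives (1R,2R)-2-(4-allyl-2,6-dimethoxyphenoxy)-1-(4-hydroxy-3,5-dimethoxyphenyl)propan-1-ol F10.
- MeI/K2CO3 in acetone gives (1R,2R)-2-(4-allyl-2,6-dimethoxyphenoxy)-1-(3,4,5-trimethoxyphenyl)propan-1-ol F11.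
- Ac2O/pyridine/DMAP acetylates F11 with retention, and the fallback comes back at 5.

## Further compounds
F1 | step 2 | rac-erythro-2-(4-allyl-2,6-dimethoxyphenoxy)-1-(4-hydroxy-3,5-dimethoxyphenyl)propan-1-ol (racemate, 1S,2R enantiomer drawn) | C=CCc1cc(OC)c(O[C@H](C)[C@@H](O)c2cc(OC)c(O)c(OC)c2)c(OC)c1
F2 | step 2 | rac-erythro-2-(4-allyl-2,6-dimethoxyphenoxy)-1-(3,4,5-trimethoxyphenyl)propan-1-ol (racemate, 1S,2R enantiomer drawn) | C=CCc1cc(OC)c(O[C@H](C)[C@@H](O)c2cc(OC)c(OC)c(OC)c2)c(OC)c1
F3 | step 2 | (1R,2S)-2-(4-allyl-2,6-dimethoxyphenoxy)-1-(3,4,5-trimethoxyphenyl)propyl isobutyrate | C=CCc1cc(OC)c(O[C@@H](C)[C@H](OC(=O)C(C)C)c2cc(OC)c(OC)c(OC)c2)c(OC)c1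
F4 | step 2 | (1S,2R)-2-(4-allyl-2,6-dimethoxyphenoxy)-1-(3,4,5-trimethoxyphenyl)propan-1-ol (single enantiomer) | C=CCc1cc(OC)c(O[C@H](C)[C@@H](O)c2cc(OC)c(OC)c(OC)c2)c(OC)c1
F5 | step 1 | ethyl (R)-2-(4-allyl-2,6-dimethoxyphenoxy)propanoate | C=CCc1cc(OC)c(O[C@H](C)C(=O)OCC)c(OC)c1
F6 | step 1 | (R)-2-(4-allyl-2,6-dimethoxyphenoxy)propanal | C=CCc1cc(OC)c(O[C@H](C)C=O)c(OC)c1
F7 | step 1 | (2R)-2-(4-allyl-2,6-dimethoxyphenoxy)-1-(4-hydroxy-3,5-dimethoxyphenyl)propan-1-ol (C1 epimers) | C=CCc1cc(OC)c(O[C@H](C)C(O)c2cc(OC)c(O)c(OC)c2)c(OC)c1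
F8 | step 1 | 4-[(2R)-1-bromo-2-(4-allyl-2,6-dimethoxyphenoxy)propyl]-2,6-dimethoxyphenol (C1 epimers) | C=CCc1cc(OC)c(O[C@H](C)C(Br)c2cc(OC)c(O)c(OC)c2)c(OC)c1
F9 | step 1 | (R)-4-[2-(4-allyl-2,6-dimethoxyphenoxy)propylidene]-2,6-dimethoxycyclohexa-2,5-dien-1-one | C=CCc1cc(OC)c(O[C@H](C)C=C2C=C(OC)C(=O)C(OC)=C2)c(OC)c1
F10 | step 3 | (1R,2R)-2-(4-allyl-2,6-dimethoxyphenoxy)-1-(4-hydroxy-3,5-dimethoxyphenyl)propan-1-ol | C=CCc1cc(OC)c(O[C@H](C)[C@H](O)c2cc(OC)c(O)c(OC)c2)c(OC)c1
F11 | step 3 | (1R,2R)-2-(4-allyl-2,6-dimethoxyphenoxy)-1-(3,4,5-trimethoxyphenyl)propan-1-ol | C=CCc1cc(OC)c(O[C@H](C)[C@H](O)c2cc(OC)c(OC)c(OC)c2)c(OC)c1
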